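Numbering: pyranone O1, C2(=O), C3(OMe), C4(OH), C5(Me), C6; side chain C1' (CH2 on C6) to C11' (benzylic CH2).
Retrosynthesis: the MOM acetal comes off first, then C1'–C2' is cut (pyranonylmethyl bromide + (E)-alkenylalane from a terminal alkyne), then C3'–C4' (acetylide + primary iodide), and last Ph–C11' and C7'–C8' together.
That last cut is open because C8'–C9'(Me)=C10'–C11' is an isoprene unit carrying phenyl on C11' and the alkene carbon C7' on C8'; phenyl triflate, isoprene and a C4'–C7' alkenylboronate should give it in one palladium-catalysed 1,4-difunctionalisation.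
Forward: (Z)-iodoalkene → boronate → three-component coupling → desilylation, iodination, ethynylation → methylalumination and coupling with the bromide of the separately built pyranone (Claisen, dianion acylation, lactonisation; the only ring closure) → deprotection.
Stereochemistry: there is no stereocentre; 6'Z comes from the iodo-Wittig step and retentive borylation and transmetalation, 9'E from the syn π-allyl of the key step, 2'E from syn methylalumination and retentive coupling.

Key step: step 4

Assumption: 3-(tert-butyldimethylsilyloxy)propan-1-ol is taken as a catalogue compound; the C4'–C6' segment needs this three-carbon unit, since a four-carbon diol would place one CH2 too many between oxygen and the alkene.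

Step 1
Reactants: 1 3-(tert-butyldimethylsilyloxy)propan-1-ol
Product: 2 3-(tert-butyldimethylsilyloxy)propanal
Conditions: PhI(OAc)2, TEMPO (10 mol%), CH2Cl2, rt
Reagents that add atoms: none
Why: TEMPO-catalysed oxidation with PhI(OAc)2 should stop at the aldehyde and leave the silyl ether untouched; no stereocentre forms.

Step 2
Reactants: 2 3-(tert-butyldimethylsilyloxy)propanal; 3 ethyltriphenylphosphonium iodide
Product: 4 (Z)-tert-butyl[(4-iodopent-3-en-1-yl)oxy]dimethylsilane
Conditions: 3, n-BuLi, THF, rt; I2, −78 °C; NaN(SiMe3)2, −20 °C; then 2, −78 °C → rt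
Reagents that add atoms: iodine, II
Why: Stork–Zhao-type iodo-Wittig olefination, in which the non-stabilised α-iodo ylide made in the flask adds to the aldehyde under kinetic control and should give the (Z)-2-iodoalkene that fixes the later C6'=C7' geometry.

Step 3
Reactants: 4 (Z)-tert-butyl[(4-iodopent-3-en-1-yl)oxy]dimethylsilane
Product: 6 pinacol (E)-5-(tert-butyldimethylsilyloxy)pent-2-en-2-ylboronate (boron cis to the chain), via alkenyllithium 5 (not isolated)
Conditions: t-BuLi (2.1 equiv), Et2O, −78 °C; then i-PrOBpin, −78 °C → rt; aq. NH4Cl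
Reagents that add atoms: 2-isopropoxy-4,4,5,5-tetramethyl-1,3,2-dioxaborolane, CC(C)OB1OC(C)(C)C(C)(C)O1
Why: Lithium–iodine exchange on an alkenyl iodide and trapping of the alkenyllithium with a borate ester both run with retention at −78 °C, so boron should end cis to the CH2CH2OTBS chain.

Step 4
Reactants: 6 pinacol (E)-5-(tert-butyldimethylsilyloxy)pent-2-en-2-ylboronate; 7 phenyl trifluoromethanesulfonate; 8 isoprene
Product: 9 tert-butyl{[(3Z,6E)-4,6-dimethyl-8-phenylocta-3,6-dien-1-yl]oxy}dimethylsilane
Conditions: Pd2(dba)3 (2.5 mol%), 4-tert-butyl-2-(pyridin-2-yl)-4,5-dihydrooxazole (6 mol%), KF (2 equiv), 8 (5 equiv), DMA, 55 °C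
Reagents that add atoms: none
Why: Oxidative addition of 7 to the zerovalent palladium–pyridine-oxazoline complex gives a cationic phenylpalladium species that inserts the monosubstituted alkene of isoprene with phenyl going to the CH2 terminus (C11'), leaving a π-allyl over C10', C9' and C8'; fluoride-assisted transmetalation of 6 and reductive elimination at the unsubstituted terminus C8' then complete the cycle. The closest known reaction type is the palladium-catalysed three-component 1,4-carbodifunctionalisation of butadiene and isoprene with an sp2 triflate and an organoboron reagent, which gives skipped dienes. No ring closes and no stereocentre forms; C9'=C10' should be E because the CH2Ph substituent on C10' sits syn in the π-allyl (anti would clash with the C8' hydrogens), and the C6'=C7' geometry is carried over from 6 because alkenyl transmetalation is retentive. The step needs insertion at the vinyl and not the isopropenyl end, 1,4- and not 1,2-capture, and insertion ahead of direct phenyl–alkenyl coupling. The first two are favoured by the methyl group on C9', which hinders both the isopropenyl carbon and the internal allyl terminus, and by the electronically unsymmetrical bidentate nitrogen ligand; the third by the phosphine-free cationic catalyst and the excess of isoprene.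

Step 5
Reactants: 9 tert-butyl{[(3Z,6E)-4,6-dimethyl-8-phenylocta-3,6-dien-1-yl]oxy}dimethylsilane
Product: 10 (3Z,6E)-4,6-dimethyl-8-phenylocta-3,6-dien-1-ol
Conditions: Bu4NF, THF, 0 °C → rt; aq. NH4Cl
Reagents that add atoms: none
Why: Fluoride-mediated cleavage of a primary silyl ether, to which the skipped diene is inert.

Step 6
Reactants: 10 (3Z,6E)-4,6-dimethyl-8-phenylocta-3,6-dien-1-ol
Product: 11 (3Z,6E)-1-iodo-4,6-dimethyl-8-phenylocta-3,6-diene
Conditions: I2, PPh3, imidazole, CH2Cl2, 0 °C → rt
Reagents that add atoms: iodine, II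
Why: Appel-type iodination converts the primary alcohol into the iodide by SN2 displacement of the oxyphosphonium group under neutral conditions that do not touch the alkenes.

Step 7
Reactants: 11 (3Z,6E)-1-iodo-4,6-dimethyl-8-phenylocta-3,6-diene
Product: 12 (5Z,8E)-6,8-dimethyl-10-phenyldeca-5,8-dien-1-yne
Conditions: LiC≡CH·H2NCH2CH2NH2, DMSO, 15 °C → rt
Reagents that add atoms: lithium acetylide–ethylenediamine complex, [Li]C#C.NCCN
Why: SN2 alkylation of lithium acetylide by a primary iodide in DMSO is a standard route to terminal alkynes and should outrun E2 at or below room temperature; it forms C3'–C4'.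

Step 8
Reactants: 13 methyl methoxyacetate; 14 propanoyl chloride
Product: 15 methyl 2-methoxy-3-oxopentanoate (racemic)
Conditions: 13 (2 equiv), LiN(i-Pr)2 (2 equiv), THF, −78 °C; then 14 (1 equiv); aq. NH4Cl
Reagents that add atoms: none
Why: Crossed Claisen acylation of the lithium enolate of an α-alkoxy ester by an acid chloride, with the second equivalent of enolate taking up the acidic proton of the β-keto ester; the new stereocentre is later lost.

Step 9
Reactants: 15 methyl 2-methoxy-3-oxopentanoate; 16 N-methoxy-N-methylacetamide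
Product: 18 methyl 2-methoxy-4-methyl-3,5-dioxohexanoate (mixture of diastereomers and enol forms), via dilithium dienolate 17 (not isolated)
Conditions: LiN(i-Pr)2 (2.2 equiv), THF, −78 → 0 °C; then 16, −78 → 0 °C; aq. HCl
Reagents that add atoms: none
Why: γ-Acylation of a β-keto ester dianion by a Weinreb amide, whose chelated tetrahedral adduct prevents over-addition and collapses to the 3,5-diketo ester on acidic work-up.

Step 10
Reactants: 18 methyl 2-methoxy-4-methyl-3,5-dioxohexanoate
Product: 19 4-hydroxy-3-methoxy-5,6-dimethyl-2H-pyran-2-one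
Conditions: DBU, toluene, 80 °C; then aq. HCl
Reagents that add atoms: none
Why: Base-mediated lactonisation of a 3,5-diketo ester (enol oxygen of the C5 ketone onto the ester, 6-exo-trig, loss of methanol) is the classical entry to 4-hydroxy-2-pyranones and turns both former stereocentres into sp2 carbons.

Step 11
Reactants: 19 4-hydroxy-3-methoxy-5,6-dimethyl-2H-pyran-2-one
Product: 20 3-methoxy-4-(methoxymethoxy)-5,6-dimethyl-2H-pyran-2-one
Conditions: MOMCl, i-Pr2NEt, CH2Cl2, 0 °C → rt
Reagents that add atoms: chloromethyl methyl ether, COCCl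
Why: O-alkylation of the vinylogous acid with a hard chloromethyl ether and an amine base is expected on the C4 oxygen and masks the acidic hydroxyl for the organometallic coupling.

Step 12
Reactants: 20 3-methoxy-4-(methoxymethoxy)-5,6-dimethyl-2H-pyran-2-one
Product: 21 6-(bromomethyl)-3-methoxy-4-(methoxymethoxy)-5-methyl-2H-pyran-2-one
Conditions: NBS (1.05 equiv), AIBN (5 mol%), PhCF3, 80 °C
Reagents that add atoms: N-bromosuccinimide, O=C1CCC(=O)N1Br
Why: Wohl–Ziegler bromination should take the C6 methyl, whose radical is delocalised through C5, C3 and the lactone carbonyl while that of the C5 methyl is only cross-conjugated, as is known for simpler 4-alkoxy-5,6-dimethyl-2-pyranones.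

Step 13
Reactants: 12 (5Z,8E)-6,8-dimethyl-10-phenyldeca-5,8-dien-1-yne; 21 6-(bromomethyl)-3-methoxy-4-(methoxymethoxy)-5-methyl-2H-pyran-2-one
Product: 23 3-methoxy-4-(methoxymethoxy)-5-methyl-6-[(2E,6Z,9E)-3,7,9-trimethyl-11-phenylundeca-2,6,9-trien-1-yl]-2H-pyran-2-one, via alkenyldimethylalane 22 (not isolated)
Conditions: Me3Al (2 equiv), Cp2ZrCl2 (20 mol%), CH2Cl2, 0 °C → rt; volatiles removed; then 21, Pd(PPh3)4 (5 mol%), THF, 0 °C → rt
Reagents that add atoms: trimethylaluminium, C[Al](C)C
Why: Negishi zirconium-catalysed methylalumination adds methyl and aluminium syn across the terminal alkyne with aluminium on the terminal carbon, and the (E)-alkenylalane should couple with the allylic-type pyranonylmethyl bromide under zerovalent palladium with retention, forming C1'–C2' and the 2'E alkene.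

Step 14
Reactants: 23 3-methoxy-4-(methoxymethoxy)-5-methyl-6-[(2E,6Z,9E)-3,7,9-trimethyl-11-phenylundeca-2,6,9-trien-1-yl]-2H-pyran-2-one
Product: 24 lehualide A
Conditions: HCl (0.5 M in MeOH), 0 °C → rt
Reagents that add atoms: none
Why: Acid-catalysed acetal exchange to methanol should remove the MOM group from the vinylogous ester oxygen much faster than the isolated trisubstituted alkenes are protonated, freeing the 4-hydroxy-2-pyranone.

Compound list
1 | 3-(tert-butyldimethylsilyloxy)propan-1-ol | CC(C)(C)[Si](C)(C)OCCCO | starting material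
2 | 3-(tert-butyldimethylsilyloxy)propanal | CC(C)(C)[Si](C)(C)OCCC=O | intermediate
3 | ethyltriphenylphosphonium iodide | CC[P+](c1ccccc1)(c1ccccc1)c1ccccc1.[I-] | starting material
4 | (Z)-tert-butyl[(4-iodopent-3-en-1-yl)oxy]dimethylsilane | CC(C)(C)[Si](C)(C)OCC/C=C(/C)I | intermediate
5 | (E)-[5-(tert-butyldimethylsilyloxy)pent-2-en-2-yl]lithium, lithium cis to the chain | CC(C)(C)[Si](C)(C)OCC/C=C(/C)[Li] | intermediate
6 | pinacol (E)-5-(tert-butyldimethylsilyloxy)pent-2-en-2-ylboronate, boron cis to the chain | CC(C)(C)[Si](C)(C)OCC/C=C(/C)B1OC(C)(C)C(C)(C)O1 | intermediate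
7 | phenyl trifluoromethanesulfonate | O=S(=O)(Oc1ccccc1)C(F)(F)F | starting material
8 | isoprene | C=CC(C)=C | starting material
9 | tert-butyl{[(3Z,6E)-4,6-dimethyl-8-phenylocta-3,6-dien-1-yl]oxy}dimethylsilane | CC(C)(C)[Si](C)(C)OCC/C=C(/C)C/C(C)=C/Cc1ccccc1 | intermediate
10 | (3Z,6E)-4,6-dimethyl-8-phenylocta-3,6-dien-1-ol | OCC/C=C(/C)C/C(C)=C/Cc1ccccc1 | intermediate
11 | (3Z,6E)-1-iodo-4,6-dimethyl-8-phenylocta-3,6-diene | ICC/C=C(/C)C/C(C)=C/Cc1ccccc1 | intermediate
12 | (5Z,8E)-6,8-dimethyl-10-phenyldeca-5,8-dien-1-yne | C#CCC/C=C(/C)C/C(C)=C/Cc1ccccc1 | intermediate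
13 | methyl methoxyacetate | COCC(=O)OC | starting material
14 | propanoyl chloride | CCC(Cl)=O | starting material
15 | methyl 2-methoxy-3-oxopentanoate (racemic) | CCC(=O)C(OC)C(=O)OC | intermediate
16 | N-methoxy-N-methylacetamide | CON(C)C(C)=O | starting material
17 | dilithium dienolate of methyl 2-methoxy-3-oxopentanoate | CC=C([O-])C(OC)=C([O-])OC.[Li+].[Li+] | intermediate
18 | methyl 2-methoxy-4-methyl-3,5-dioxohexanoate (mixture of diastereomers and enol forms) | COC(=O)C(OC)C(=O)C(C)C(C)=O | intermediate
19 | 4-hydroxy-3-methoxy-5,6-dimethyl-2H-pyran-2-one | COc1c(O)c(C)c(C)oc1=O | intermediate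
20 | 3-methoxy-4-(methoxymethoxy)-5,6-dimethyl-2H-pyran-2-one | COCOc1c(C)c(C)oc(=O)c1OC | intermediate
21 | 6-(bromomethyl)-3-methoxy-4-(methoxymethoxy)-5-methyl-2H-pyran-2-one | COCOc1c(C)c(CBr)oc(=O)c1OC | intermediate
22 | dimethyl[(1E,5Z,8E)-2,6,8-trimethyl-10-phenyldeca-1,5,8-trien-1-yl]alumane | C[Al](C)/C=C(\C)CC/C=C(/C)C/C(C)=C/Cc1ccccc1 | intermediate
23 | 3-methoxy-4-(methoxymethoxy)-5-methyl-6-[(2E,6Z,9E)-3,7,9-trimethyl-11-phenylundeca-2,6,9-trien-1-yl]-2H-pyran-2-one | COCOc1c(C)c(C/C=C(\C)CC/C=C(/C)C/C(C)=C/Cc2ccccc2)oc(=O)c1OC | intermediate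
24 | lehualide A, 4-hydroxy-3-methoxy-5-methyl-6-[(2E,6Z,9E)-3,7,9-trimethyl-11-phenylundeca-2,6,9-trien-1-yl]-2H-pyran-2-one | COc1c(O)c(C)c(C/C=C(\C)CC/C=C(/C)C/C(C)=C/Cc2ccccc2)oc1=O | target

Total step count: 14. Longest linear sequence: 9 steps (steps 1–7, 13, 14); the pyranone branch (steps 8–12) joins at step 13.

Steps most likely to fail

Step 4. The cationic phenylpalladium species may insert isoprene at the isopropenyl end, the π-allyl may be captured at the internal terminus (1,2-addition), or phenyl may couple directly with the boronate before insertion; each would give an isomeric or truncated chain. The fallback sets out from 6 and returns at 9, with the C8'–C11' unit made beforehand so that only the C7'–C8' bond is formed by palladium. Phenylacetaldehyde and Ph3P=C(Me)CO2Et (CH2Cl2, rt) should give ethyl (E)-2-methyl-4-phenylbut-2-enoate F1 by Wittig olefination. Reduction with i-Bu2AlH (CH2Cl2, −78 °C) gives (E)-2-methyl-4-phenylbut-2-en-1-ol F2, and ClCO2Me with pyridine gives methyl (E)-2-methyl-4-phenylbut-2-en-1-yl carbonate F3. F3 and 6 are then joined by an allyl–alkenyl Suzuki–Miyaura coupling (Pd2(dba)3, PPh3, THF, 50 °C), in which the methoxide released on ionisation activates the boronate and the alkenyl group goes to the primary allyl terminus, giving 9.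

Step 13. The alane or residual Me3Al may attack the pyranone carbonyl, the Lewis acid may strip the MOM acetal, or methyl may transfer in place of the alkenyl group. The fallback sets out from 12 and 21 and returns at 23, with the polarity of the coupling reversed. Alkyne 12 is methylaluminated as before to 22 and quenched with I2 (THF, −30 °C) to give (1E,5Z,8E)-1-iodo-2,6,8-trimethyl-10-phenyldeca-1,5,8-triene F8. Bromide 21 is converted with Zn dust and LiCl in THF into [3-methoxy-4-(methoxymethoxy)-5-methyl-2-oxo-2H-pyran-6-yl]methylzinc bromide F9. Negishi coupling of F8 and F9 (Pd(PPh3)4, THF, rt) then gives 23 without any aluminium reagent meeting the pyranone.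

Step 12. Hydrogen abstraction may occur at the C5 methyl or at the acetal methylene, or the C6 methyl may be brominated twice. The fallback sets out from 15 and returns at 21, with the C1' oxygen built in from the start. The dianion of 15 (LiN(i-Pr)2, THF) is acylated with methyl (tert-butyldimethylsilyloxy)acetate to give methyl 6-(tert-butyldimethylsilyloxy)-2-methoxy-4-methyl-3,5-dioxohexanoate F4. DBU in toluene closes it to 6-[(tert-butyldimethylsilyloxy)methyl]-4-hydroxy-3-methoxy-5-methyl-2H-pyran-2-one F5, and MOMCl with i-Pr2NEt gives 6-[(tert-butyldimethylsilyloxy)methyl]-3-methoxy-4-(methoxymethoxy)-5-methyl-2H-pyran-2-one F6. Bu4NF buffered with AcOH frees 6-(hydroxymethyl)-3-methoxy-4-(methoxymethoxy)-5-methyl-2H-pyran-2-one F7, and CBr4 with PPh3 (CH2Cl2, 0 °C) converts it into 21.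

Further compounds
F1 | step 4 | ethyl (E)-2-methyl-4-phenylbut-2-enoate | CCOC(=O)/C(C)=C/Cc1ccccc1
F2 | step 4 | (E)-2-methyl-4-phenylbut-2-en-1-ol | OC/C(C)=C/Cc1ccccc1
F3 | step 4 | methyl (E)-2-methyl-4-phenylbut-2-en-1-yl carbonate | COC(=O)OC/C(C)=C/Cc1ccccc1
F4 | step 12 | methyl 6-(tert-butyldimethylsilyloxy)-2-methoxy-4-methyl-3,5-dioxohexanoate | COC(=O)C(OC)C(=O)C(C)C(=O)CO[Si](C)(C)C(C)(C)C
F5 | step 12 | 6-[(tert-butyldimethylsilyloxy)methyl]-4-hydroxy-3-methoxy-5-methyl-2H-pyran-2-one | COc1c(O)c(C)c(CO[Si](C)(C)C(C)(C)C)oc1=O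
F6 | step 12 | 6-[(tert-butyldimethylsilyloxy)methyl]-3-methoxy-4-(methoxymethoxy)-5-methyl-2H-pyran-2-one | COCOc1c(C)c(CO[Si](C)(C)C(C)(C)C)oc(=O)c1OC
F7 | step 12 | 6-(hydroxymethyl)-3-methoxy-4-(methoxymethoxy)-5-methyl-2H-pyran-2-one | COCOc1c(C)c(CO)oc(=O)c1OC
F8 | step 13 | (1E,5Z,8E)-1-iodo-2,6,8-trimethyl-10-phenyldeca-1,5,8-triene | I/C=C(\C)CC/C=C(/C)C/C(C)=C/Cc1ccccc1
F9 | step 13 | [3-methoxy-4-(methoxymethoxy)-5-methyl-2-oxo-2H-pyran-6-yl]methylzinc bromide | COCOc1c(C)c(C[Zn]Br)oc(=O)c1OC
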